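**Retrosynthetic overview**
1. The 30-membered macrodiolide is closed last at the C1'(=O)–O14 ester by a ring-closing Evans–Tishchenko reaction of seco aldehyde 43 (oxazole-4-carbaldehyde + β-hydroxy enone), which also sets C16; only one silyl ether is then removed.
2. 43 comes from a C5=C6 Horner–Wadsworth–Emmons union of epoxy enal 16 (half A) with phosphonate 41 (half B); the other ester, C1(=O)–O14', is made early by Yamaguchi acylation.
3. Half B: all-Z triene from (Z)-1,2-dichloroethene by two Sonogashira couplings and zinc reduction; C6' by ynone transfer hydrogenation and O-methylation; C16'/C14' by Kiyooka aldol and catalyst-controlled propargylation.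
4. Half A: ketol 8 by catalytic asymmetric propargylation of keto aldehyde 5; cis-oxirane by Sharpless epoxidation of a (Z,Z)-dienol; then oxidation/Wittig.
5. Ring order: both oxazole rings are bought (in 24); oxirane (step 7); macrocycle (step 26).

Assumption: the SMILES is read literally (disorazole-type numbering, primes for the methoxy half: 14S,16S, cis-(9S,10R)-oxirane, 5E,7E,11Z; 6'R,14'R,16'S, 7'Z,9'Z,11'Z); the senses of induction quoted for the two TRIP propargylations, the Kiyooka aldol and the transfer hydrogenation are assigned from the usual models, not verified, and would be checked by Mosher analysis (mirror-image catalyst if opposite).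

**Half A: ketol and epoxy enal**

Step 1
Reactants: 1 2-methyl-1-(trimethylsilyloxy)prop-1-ene; 2 (E)-but-2-enal
Product: 4 rac-(4E)-3-hydroxy-2,2-dimethylhex-4-enal, via trimethylsilyl ether 3 (not isolated)
Conditions: Sc(OTf)3 (5 mol%), CH2Cl2, −78 °C; then 1 M HCl, THF, 0 °C
Reagents that add atoms: none
Why: Mukaiyama aldol; the enol silane adds 1,2 to the enal, the product aldehyde has no α-hydrogen and does not react on, and the racemic carbinol is erased in step 2.

Step 2
Reactants: 4 rac-(4E)-3-hydroxy-2,2-dimethylhex-4-enal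
Product: 5 (4E)-2,2-dimethyl-3-oxohex-4-enal
Conditions: Dess–Martin periodinane (1.3 equiv), CH2Cl2, 0 °C to rt
Reagents that add atoms: none
Why: Dess–Martin oxidation of the allylic alcohol; the quaternary carbon between the carbonyls prevents enolisation, so the keto aldehyde can be used crude.

Step 3
Reactants: 5 (4E)-2,2-dimethyl-3-oxohex-4-enal; 6 allenylboronic acid pinacol ester
Product: 8 (2E,6S)-6-hydroxy-5,5-dimethylnon-2-en-8-yn-4-one, via pinacolboryl ether 7 (not isolated)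
Conditions: (S)-TRIP [(S)-3,3'-bis(2,4,6-triisopropylphenyl)-1,1'-binaphthyl-2,2'-diyl hydrogen phosphate] (10 mol%), 4 Å MS, toluene, −20 °C; aqueous work-up at pH 7
Reagents that add atoms: none
Why: Chiral phosphoric acid-catalysed propargylboration (SE2' through a six-membered transition state) is chemoselective for the aldehyde over the hindered enone, and the (S)-catalyst directs Si-face attack to give 6S (C14).

Step 4
Reactants: 9 ethyl (2Z)-3-iodoprop-2-enoate
Product: 10 (2Z)-3-iodoprop-2-en-1-ol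
Conditions: i-Bu2AlH (2.2 equiv), CH2Cl2, −78 °C; aq. potassium sodium tartrate
Reagents that add atoms: none
Why: Ester reduction with i-Bu2AlH at low temperature keeps the Z-iodoalkene geometry.

Step 5
Reactants: 8 (2E,6S)-6-hydroxy-5,5-dimethylnon-2-en-8-yn-4-one; 10 (2Z)-3-iodoprop-2-en-1-ol
Product: 11 (2E,6S,10Z)-6,12-dihydroxy-5,5-dimethyldodeca-2,10-dien-8-yn-4-one
Conditions: PdCl2(PPh3)2 (3 mol%), CuI (6 mol%), Et3N, THF, rt
Reagents that add atoms: none
Why: Sonogashira coupling proceeds with retention of the Z-alkene; free hydroxyls are tolerated and a tertiary amine base avoids aza-Michael addition to the enone.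

Step 6
Reactants: 11 (2E,6S,10Z)-6,12-dihydroxy-5,5-dimethyldodeca-2,10-dien-8-yn-4-one
Product: 12 (2E,6S,8Z,10Z)-6,12-dihydroxy-5,5-dimethyldodeca-2,8,10-trien-4-one
Conditions: H2 (1 atm), Pd on CaCO3 poisoned with Pb(OAc)2, quinoline, EtOAc, 0 °C, stopped at 1 equiv H2
Reagents that add atoms: none
Why: Lindlar-type syn semi-hydrogenation of the enyne gives the 8Z alkene while the poisoned catalyst leaves the trans enone alkene alone.

Step 7
Reactants: 12 (2E,6S,8Z,10Z)-6,12-dihydroxy-5,5-dimethyldodeca-2,8,10-trien-4-one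
Product: 13 (2E,6S,8Z)-6-hydroxy-9-[(2R,3S)-3-(hydroxymethyl)oxiran-2-yl]-5,5-dimethylnona-2,8-dien-4-one
Conditions: Ti(OiPr)4 (1.0 equiv), L-(+)-diethyl tartrate (1.2 equiv), t-BuOOH (2 equiv), 4 Å MS, CH2Cl2, −20 °C
Reagents that add atoms: tert-butyl hydroperoxide, CC(C)(C)OO
Why: Sharpless asymmetric epoxidation oxidises only the allylic-alcohol alkene, and L-(+)-tartrate gives the (2S,3R)-oxiranemethanol, i.e. the cis-(9S,10R)-oxirane.

Step 8
Reactants: 13 (2E,6S,8Z)-6-hydroxy-9-[(2R,3S)-3-(hydroxymethyl)oxiran-2-yl]-5,5-dimethylnona-2,8-dien-4-one; 14 (triphenylphosphoranylidene)acetaldehyde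
Product: 16 (2E)-3-{(2S,3R)-3-[(1Z,4S,7E)-4-hydroxy-5,5-dimethyl-6-oxonona-1,7-dien-1-yl]oxiran-2-yl}prop-2-enal, via epoxy aldehyde 15 (not isolated)
Conditions: TEMPO (0.2 equiv), PhI(OAc)2 (1.1 equiv), CH2Cl2, rt; then 14 (2.5 equiv), rt
Reagents that add atoms: none
Why: TEMPO/PhI(OAc)2 oxidises the primary alcohol in preference to the hindered secondary ketol, and the sensitive cis-epoxy aldehyde is trapped at once by an E-selective Wittig reaction with the stabilised ylide.

**Half B: side chain and phosphonate ester**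

Step 9
Reactants: 2 (E)-but-2-enal; 17 1-methoxy-2-methyl-1-(trimethylsilyloxy)prop-1-ene
Product: 19 methyl (3S,4E)-3-hydroxy-2,2-dimethylhex-4-enoate, via trimethylsilyl ether 18 (not isolated)
Conditions: N-tosyl-D-valine and BH3·THF (1.0 equiv each), CH2Cl2, 0 °C to rt; then 2 and 17, −78 °C; 1 M HCl work-up
Reagents that add atoms: none
Why: Kiyooka aldol (Mukaiyama aldol promoted by a valine-derived oxazaborolidinone); the promoter shields one aldehyde face, giving 3S (C16').

Step 10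
Reactants: 19 methyl (3S,4E)-3-hydroxy-2,2-dimethylhex-4-enoate
Product: 20 methyl (3S,4E)-2,2-dimethyl-3-(triethylsilyloxy)hex-4-enoate
Conditions: Et3SiOTf (1.2 equiv), 2,6-lutidine, CH2Cl2, −78 °C
Reagents that add atoms: triethylsilyl trifluoromethanesulfonate, CC[Si](CC)(CC)OS(=O)(=O)C(F)(F)F
Why: Silylation with the triflate protects the hindered allylic alcohol that must not be acylated later.

Step 11
Reactants: 20 methyl (3S,4E)-2,2-dimethyl-3-(triethylsilyloxy)hex-4-enoate
Product: 21 (3S,4E)-2,2-dimethyl-3-(triethylsilyloxy)hex-4-enal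
Conditions: i-Bu2AlH (1.1 equiv), CH2Cl2, −78 °C; MeOH, then aq. potassium sodium tartrate
Reagents that add atoms: none
Why: Partial ester reduction; the tetrahedral aluminium intermediate of this neopentyl-type ester is expected to persist at −78 °C and release the aldehyde only on work-up.

Step 12
Reactants: 21 (3S,4E)-2,2-dimethyl-3-(triethylsilyloxy)hex-4-enal; 6 allenylboronic acid pinacol ester
Product: 23 (4R,6S,7E)-5,5-dimethyl-6-(triethylsilyloxy)non-7-en-1-yn-4-ol, via pinacolboryl ether 22 (not isolated)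
Conditions: (R)-TRIP (10 mol%), 4 Å MS, toluene, −20 °C; aqueous work-up at pH 7
Reagents that add atoms: none
Why: Chiral phosphoric acid-catalysed propargylboration under catalyst control; the (R)-catalyst directs Re-face attack to give 4R (C14'), syn to the silyloxy group.

Step 13
Reactants: 24 methyl 2-(chloromethyl)-1,3-oxazole-4-carboxylate; 25 triethyl phosphite
Product: 26 methyl 2-[(diethoxyphosphoryl)methyl]-1,3-oxazole-4-carboxylate
Conditions: neat 25 (3 equiv), 130 °C
Reagents that add atoms: none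
Why: Michaelis–Arbuzov reaction of the activated heteroarylmethyl chloride.

Step 14
Reactants: 26 methyl 2-[(diethoxyphosphoryl)methyl]-1,3-oxazole-4-carboxylate
Product: 27 2-[(diethoxyphosphoryl)methyl]-1,3-oxazole-4-carboxylic acid
Conditions: LiOH (1.2 equiv), THF/H2O, 0 °C; then 1 M HCl to pH 3
Reagents that add atoms: lithium hydroxide, [Li+].[OH-]
Why: Saponification of the carboxylate methyl ester is much faster than hydrolysis of the phosphonate ethyl esters.

Step 15
Reactants: 27 2-[(diethoxyphosphoryl)methyl]-1,3-oxazole-4-carboxylic acid; 23 (4R,6S,7E)-5,5-dimethyl-6-(triethylsilyloxy)non-7-en-1-yn-4-ol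
Product: 29 (4R,6S,7E)-5,5-dimethyl-6-(triethylsilyloxy)non-7-en-1-yn-4-yl 2-[(diethoxyphosphoryl)methyl]-1,3-oxazole-4-carboxylate, via mixed anhydride 28 (not isolated)
Conditions: 2,4,6-trichlorobenzoyl chloride, Et3N, THF, rt; then 23, DMAP, toluene, rt
Reagents that add atoms: none
Why: Yamaguchi esterification forms the C1(=O)–O14' bond at the acyl carbon, so C14' keeps its R configuration.

**Half B: methoxy oxazole head**

Step 16
Reactants: 24 methyl 2-(chloromethyl)-1,3-oxazole-4-carboxylate; 30 3-(trimethylsilyl)prop-2-ynal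
Product: 32 rac-methyl 2-[2-hydroxy-4-(trimethylsilyl)but-3-yn-1-yl]-1,3-oxazole-4-carboxylate, via organozinc chloride 31 (not isolated)
Conditions: Zn dust (activated with Me3SiCl), LiCl, THF, rt; then 30, 0 °C; aq. NH4Cl
Reagents that add atoms: none
Why: Reformatsky-type zinc insertion into the heteroarylmethyl chloride, then 1,2-addition to the ynal; the ester is tolerated.

Step 17
Reactants: 32 rac-methyl 2-[2-hydroxy-4-(trimethylsilyl)but-3-yn-1-yl]-1,3-oxazole-4-carboxylate
Product: 33 methyl 2-[2-oxo-4-(trimethylsilyl)but-3-yn-1-yl]-1,3-oxazole-4-carboxylate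
Conditions: Dess–Martin periodinane (1.2 equiv), CH2Cl2, 0 °C; used at once
Reagents that add atoms: none
Why: Dess–Martin oxidation gives the ynone under neutral conditions.

Step 18
Reactants: 33 methyl 2-[2-oxo-4-(trimethylsilyl)but-3-yn-1-yl]-1,3-oxazole-4-carboxylate
Product: 34 methyl 2-[(2R)-2-hydroxy-4-(trimethylsilyl)but-3-yn-1-yl]-1,3-oxazole-4-carboxylate
Conditions: Ru[(R,R)-TsDPEN](p-cymene) (2 mol%), i-PrOH, rt
Reagents that add atoms: none
Why: Noyori asymmetric transfer hydrogenation of an ynone; the alkynyl group takes the place of the aryl group in the transition state, so the (R,R)-catalyst gives the R carbinol (C6').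

Step 19
Reactants: 34 methyl 2-[(2R)-2-hydroxy-4-(trimethylsilyl)but-3-yn-1-yl]-1,3-oxazole-4-carboxylate
Product: 35 methyl 2-[(2R)-2-methoxy-4-(trimethylsilyl)but-3-yn-1-yl]-1,3-oxazole-4-carboxylate
Conditions: MeI (10 equiv), Ag2O (3 equiv), 4 Å MS, Et2O, rt, dark
Reagents that add atoms: iodomethane, CI
Why: Purdie (Williamson-type) O-methylation under non-basic conditions avoids retro-aldol or β-elimination next to the oxazole and leaves C6' untouched.

Step 20
Reactants: 35 methyl 2-[(2R)-2-methoxy-4-(trimethylsilyl)but-3-yn-1-yl]-1,3-oxazole-4-carboxylate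
Product: 36 {2-[(2R)-2-methoxy-4-(trimethylsilyl)but-3-yn-1-yl]-1,3-oxazol-4-yl}methanol
Conditions: i-Bu2AlH (2.5 equiv), CH2Cl2, −78 to −20 °C; aq. potassium sodium tartrate
Reagents that add atoms: none
Why: Ester reduction to the alcohol, so that the aldehyde for the ring closure can be unveiled late by a chemoselective oxidation.

**Assembly and ring closure**

Step 21
Reactants: 36 {2-[(2R)-2-methoxy-4-(trimethylsilyl)but-3-yn-1-yl]-1,3-oxazol-4-yl}methanol; 37 (Z)-1,2-dichloroethene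
Product: 39 {2-[(2R,5Z)-6-chloro-2-methoxyhex-5-en-3-yn-1-yl]-1,3-oxazol-4-yl}methanol, via terminal alkyne 38 (not isolated)
Conditions: K2CO3 (0.2 equiv), MeOH, rt; evaporate; then 37 (8 equiv), Pd(PPh3)4 (5 mol%), CuI (10 mol%), n-BuNH2, Et2O, rt
Reagents that add atoms: none
Why: Methanolysis of the alkynylsilane, then Sonogashira mono-coupling with excess dichloroethene, which retains the Z geometry.

Step 22
Reactants: 39 {2-[(2R,5Z)-6-chloro-2-methoxyhex-5-en-3-yn-1-yl]-1,3-oxazol-4-yl}methanol; 29 (4R,6S,7E)-5,5-dimethyl-6-(triethylsilyloxy)non-7-en-1-yn-4-yl 2-[(diethoxyphosphoryl)methyl]-1,3-oxazole-4-carboxylate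
Product: 40 (2E,4S,6R,10Z,14R)-15-[4-(hydroxymethyl)-1,3-oxazol-2-yl]-14-methoxy-5,5-dimethyl-4-(triethylsilyloxy)pentadeca-2,10-diene-8,12-diyn-6-yl 2-[(diethoxyphosphoryl)methyl]-1,3-oxazole-4-carboxylate
Conditions: PdCl2(PhCN)2 (5 mol%), CuI (10 mol%), piperidine, THF, rt
Reagents that add atoms: none
Why: Sonogashira coupling of the chloroenyne with the second alkyne gives the (Z)-enediyne with retention.

Step 23
Reactants: 40 the (Z)-enediyne phosphonate
Product: 41 (2E,4S,6R,8Z,10Z,12Z,14R)-15-[4-(hydroxymethyl)-1,3-oxazol-2-yl]-14-methoxy-5,5-dimethyl-4-(triethylsilyloxy)pentadeca-2,8,10,12-tetraen-6-yl 2-[(diethoxyphosphoryl)methyl]-1,3-oxazole-4-carboxylate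
Conditions: Zn dust activated with Cu(OAc)2 and AgNO3, MeOH/H2O 1:1, rt, dark
Reagents that add atoms: none
Why: Boland reduction reduces only conjugated alkynes, both cis, giving the (7'Z,9'Z,11'Z)-triene without over-reduction; the triene is kept cold and dark afterwards.

Step 24
Reactants: 41 the all-Z triene phosphonate; 16 the epoxy enal
Product: 42 seco diol: (2E,4S,6R,8Z,10Z,12Z,14R)-15-[4-(hydroxymethyl)-1,3-oxazol-2-yl]-14-methoxy-5,5-dimethyl-4-(triethylsilyloxy)pentadeca-2,8,10,12-tetraen-6-yl 2-{(1E,3E)-4-[(2S,3R)-3-((1Z,4S,7E)-4-hydroxy-5,5-dimethyl-6-oxonona-1,7-dien-1-yl)oxiran-2-yl]buta-1,3-dien-1-yl}-1,3-oxazole-4-carboxylate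
Conditions: LiN(SiMe3)2 (2.05 equiv), THF, −78 °C; then 16 (1.1 equiv), −78 to −30 °C; aq. NH4Cl
Reagents that add atoms: none
Why: Horner–Wadsworth–Emmons olefination of the heteroarylmethyl phosphonate with the enal gives the 5E alkene; the aldehyde reacts far faster than the hindered enone at low temperature.

Step 25
Reactants: 42 seco diol
Product: 43 seco aldehyde: as 42 with the oxazol-4-ylmethanol oxidised to the oxazole-4-carbaldehyde
Conditions: MnO2 (20 equiv), CH2Cl2, rt, dark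
Reagents that add atoms: none
Why: MnO2 oxidises only the heteroaryl carbinol; the homoallylic C14 alcohol, the polyenes and the oxirane are inert.

Step 26
Reactants: 43 seco aldehyde
Product: 45 16'-O-triethylsilyl ether of the target macrodiolide, via macrocyclic hemiacetal 44 (not isolated)
Conditions: SmI2 (0.5 equiv) premixed with PhCHO (0.5 equiv) in THF until yellow; then 43 added by syringe pump to 1 mM, −10 °C, dark
Reagents that add atoms: none
Why: Proposed new method: ring-closing Evans–Tishchenko macrolactonisation, in which the trivalent samarium alkoxide of the C14 ketol adds reversibly to the electron-poor oxazole-4-carbaldehyde to give the 30-membered hemiacetal 44, and a chair-like samarium-bridged six-membered transition state then transfers the hemiacetal hydride irreversibly (1,2) to the C16 ketone, forming the C1'(=O)–O14 ester and the 16S carbinol anti to O14; the closest known reaction is the intermolecular Evans–Tishchenko coupling of heteroaryl aldehydes with β-hydroxy ketones and enones, which has not been shown as a macrocyclisation on this substrate class.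

Step 27
Reactants: 45 16'-O-triethylsilyl ether of the target
Product: 46 target macrodiolide CNP0284709.4
Conditions: Bu4NF/AcOH (1:1, 3 equiv), THF, 0 °C to rt
Reagents that add atoms: none
Why: Buffered fluoride desilylation removes the silyl ether without acyl migration in the 1,3-diol monoester or opening of the divinyl oxirane.

**Compound list**
1 | 2-methyl-1-(trimethylsilyloxy)prop-1-ene | CC(C)=CO[Si](C)(C)C | starting material
2 | (E)-but-2-enal | C/C=C/C=O | starting material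
3 | rac-(4E)-2,2-dimethyl-3-(trimethylsilyloxy)hex-4-enal | C/C=C/C(O[Si](C)(C)C)C(C)(C)C=O | intermediate
4 | rac-(4E)-3-hydroxy-2,2-dimethylhex-4-enal | C/C=C/C(O)C(C)(C)C=O | intermediate
5 | (4E)-2,2-dimethyl-3-oxohex-4-enal | C/C=C/C(=O)C(C)(C)C=O | intermediate
6 | allenylboronic acid pinacol ester | C=C=CB1OC(C)(C)C(C)(C)O1 | starting material
7 | O-pinacolboryl ether of 8 | C/C=C/C(=O)C(C)(C)[C@@H](OB1OC(C)(C)C(C)(C)O1)CC#C | intermediate
8 | (2E,6S)-6-hydroxy-5,5-dimethylnon-2-en-8-yn-4-one | C/C=C/C(=O)C(C)(C)[C@@H](O)CC#C | intermediate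
9 | ethyl (2Z)-3-iodoprop-2-enoate | CCOC(=O)/C=C\I | starting material
10 | (2Z)-3-iodoprop-2-en-1-ol | OC/C=C\I | intermediate
11 | (2E,6S,10Z)-6,12-dihydroxy-5,5-dimethyldodeca-2,10-dien-8-yn-4-one | C/C=C/C(=O)C(C)(C)[C@@H](O)CC#C/C=C\CO | intermediate
12 | (2E,6S,8Z,10Z)-6,12-dihydroxy-5,5-dimethyldodeca-2,8,10-trien-4-one | C/C=C/C(=O)C(C)(C)[C@@H](O)C/C=C\C=C/CO | intermediate
13 | (2E,6S,8Z)-6-hydroxy-9-[(2R,3S)-3-(hydroxymethyl)oxiran-2-yl]-5,5-dimethylnona-2,8-dien-4-one | C/C=C/C(=O)C(C)(C)[C@@H](O)C/C=C\[C@H]1O[C@H]1CO | intermediate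
14 | (triphenylphosphoranylidene)acetaldehyde | O=CC=P(c1ccccc1)(c1ccccc1)c1ccccc1 | starting material
15 | (2R,3R)-3-[(1Z,4S,7E)-4-hydroxy-5,5-dimethyl-6-oxonona-1,7-dien-1-yl]oxirane-2-carbaldehyde | C/C=C/C(=O)C(C)(C)[C@@H](O)C/C=C\[C@H]1O[C@H]1C=O | intermediate
16 | (2E)-3-{(2S,3R)-3-[(1Z,4S,7E)-4-hydroxy-5,5-dimethyl-6-oxonona-1,7-dien-1-yl]oxiran-2-yl}prop-2-enal | C/C=C/C(=O)C(C)(C)[C@@H](O)C/C=C\[C@H]1O[C@H]1/C=C/C=O | intermediate
17 | 1-methoxy-2-methyl-1-(trimethylsilyloxy)prop-1-ene | COC(O[Si](C)(C)C)=C(C)C | starting material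
18 | methyl (3S,4E)-2,2-dimethyl-3-(trimethylsilyloxy)hex-4-enoate | COC(=O)C(C)(C)[C@@H](O[Si](C)(C)C)/C=C/C | intermediate
19 | methyl (3S,4E)-3-hydroxy-2,2-dimethylhex-4-enoate | COC(=O)C(C)(C)[C@@H](O)/C=C/C | intermediate
20 | methyl (3S,4E)-2,2-dimethyl-3-(triethylsilyloxy)hex-4-enoate | COC(=O)C(C)(C)[C@@H](O[Si](CC)(CC)CC)/C=C/C | intermediate
21 | (3S,4E)-2,2-dimethyl-3-(triethylsilyloxy)hex-4-enal | O=CC(C)(C)[C@@H](O[Si](CC)(CC)CC)/C=C/C | intermediate
22 | O-pinacolboryl ether of 23 | CC1(C)OB(O[C@@H](C(C)(C)[C@@H](O[Si](CC)(CC)CC)/C=C/C)CC#C)OC1(C)C | intermediate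
23 | (4R,6S,7E)-5,5-dimethyl-6-(triethylsilyloxy)non-7-en-1-yn-4-ol | O[C@@H](C(C)(C)[C@@H](O[Si](CC)(CC)CC)/C=C/C)CC#C | intermediate
24 | methyl 2-(chloromethyl)-1,3-oxazole-4-carboxylate | COC(=O)c1coc(CCl)n1 | starting material
25 | triethyl phosphite | CCOP(OCC)OCC | starting material
26 | methyl 2-[(diethoxyphosphoryl)methyl]-1,3-oxazole-4-carboxylate | COC(=O)c1coc(CP(=O)(OCC)OCC)n1 | intermediate
27 | 2-[(diethoxyphosphoryl)methyl]-1,3-oxazole-4-carboxylic acid | OC(=O)c1coc(CP(=O)(OCC)OCC)n1 | intermediate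
28 | mixed anhydride of 27 with 2,4,6-trichlorobenzoic acid | O=C(OC(=O)c1c(Cl)cc(Cl)cc1Cl)c1coc(CP(=O)(OCC)OCC)n1 | intermediate
29 | (4R,6S,7E)-5,5-dimethyl-6-(triethylsilyloxy)non-7-en-1-yn-4-yl 2-[(diethoxyphosphoryl)methyl]-1,3-oxazole-4-carboxylate | CCOP(=O)(Cc1nc(co1)C(=O)O[C@@H](C(C)(C)[C@@H](O[Si](CC)(CC)CC)/C=C/C)CC#C)OCC | intermediate
30 | 3-(trimethylsilyl)prop-2-ynal | C[Si](C)(C)C#CC=O | starting material
31 | chloro{[4-(methoxycarbonyl)-1,3-oxazol-2-yl]methyl}zinc | COC(=O)c1coc(C[Zn]Cl)n1 | intermediate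
32 | rac-methyl 2-[2-hydroxy-4-(trimethylsilyl)but-3-yn-1-yl]-1,3-oxazole-4-carboxylate | COC(=O)c1coc(CC(O)C#C[Si](C)(C)C)n1 | intermediate
33 | methyl 2-[2-oxo-4-(trimethylsilyl)but-3-yn-1-yl]-1,3-oxazole-4-carboxylate | COC(=O)c1coc(CC(=O)C#C[Si](C)(C)C)n1 | intermediate
34 | methyl 2-[(2R)-2-hydroxy-4-(trimethylsilyl)but-3-yn-1-yl]-1,3-oxazole-4-carboxylate | C[Si](C)(C)C#C[C@H](O)Cc1nc(co1)C(=O)OC | intermediate
35 | methyl 2-[(2R)-2-methoxy-4-(trimethylsilyl)but-3-yn-1-yl]-1,3-oxazole-4-carboxylate | C[Si](C)(C)C#C[C@H](OC)Cc1nc(co1)C(=O)OC | intermediate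
36 | {2-[(2R)-2-methoxy-4-(trimethylsilyl)but-3-yn-1-yl]-1,3-oxazol-4-yl}methanol | C[Si](C)(C)C#C[C@H](OC)Cc1nc(CO)co1 | intermediate
37 | (Z)-1,2-dichloroethene | Cl/C=C\Cl | starting material
38 | {2-[(2R)-2-methoxybut-3-yn-1-yl]-1,3-oxazol-4-yl}methanol | C#C[C@H](OC)Cc1nc(CO)co1 | intermediate
39 | {2-[(2R,5Z)-6-chloro-2-methoxyhex-5-en-3-yn-1-yl]-1,3-oxazol-4-yl}methanol | Cl/C=C\C#C[C@H](OC)Cc1nc(CO)co1 | intermediate
40 | (2E,4S,6R,10Z,14R)-15-[4-(hydroxymethyl)-1,3-oxazol-2-yl]-14-methoxy-5,5-dimethyl-4-(triethylsilyloxy)pentadeca-2,10-diene-8,12-diyn-6-yl 2-[(diethoxyphosphoryl)methyl]-1,3-oxazole-4-carboxylate | CCOP(=O)(Cc1nc(co1)C(=O)O[C@@H](C(C)(C)[C@@H](O[Si](CC)(CC)CC)/C=C/C)CC#C/C=C\C#C[C@H](OC)Cc1nc(CO)co1)OCC | intermediate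
41 | (2E,4S,6R,8Z,10Z,12Z,14R)-15-[4-(hydroxymethyl)-1,3-oxazol-2-yl]-14-methoxy-5,5-dimethyl-4-(triethylsilyloxy)pentadeca-2,8,10,12-tetraen-6-yl 2-[(diethoxyphosphoryl)methyl]-1,3-oxazole-4-carboxylate | CCOP(=O)(Cc1nc(co1)C(=O)O[C@@H](C(C)(C)[C@@H](O[Si](CC)(CC)CC)/C=C/C)C\C=C/C=C\C=C/[C@H](OC)Cc1nc(CO)co1)OCC | intermediate
42 | seco diol (name as in step 24): half A oxazole-4-carboxylate with (5E,7E)-diene, (9S,10R)-oxirane, 11Z alkene, free 14S-OH and C16 enone, esterified to O14' of half B bearing 16'S-OSiEt3, all-Z triene, 6'R-OMe and an oxazol-4-ylmethanol | C/C=C/C(=O)C(C)(C)[C@@H](O)C/C=C\[C@H]1O[C@H]1/C=C/C=C/c1nc(co1)C(=O)O[C@@H](C(C)(C)[C@@H](O[Si](CC)(CC)CC)/C=C/C)C\C=C/C=C\C=C/[C@H](OC)Cc1nc(CO)co1 | intermediate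
43 | seco aldehyde: 42 with the half B oxazol-4-ylmethanol oxidised to the 4-carbaldehyde | C/C=C/C(=O)C(C)(C)[C@@H](O)C/C=C\[C@H]1O[C@H]1/C=C/C=C/c1nc(co1)C(=O)O[C@@H](C(C)(C)[C@@H](O[Si](CC)(CC)CC)/C=C/C)C\C=C/C=C\C=C/[C@H](OC)Cc1nc(C=O)co1 | intermediate
44 | macrocyclic hemiacetal: 30-membered ring closed by O14 on the half B formyl carbon (CH(OH), both epimers; samarium-bound in the flask), C16 still a ketone | C/C=C/C(=O)C(C)(C)[C@@H]1C/C=C\[C@H]2O[C@H]2/C=C/C=C/c2nc(co2)C(=O)O[C@@H](C(C)(C)[C@@H](O[Si](CC)(CC)CC)/C=C/C)C\C=C/C=C\C=C/[C@H](OC)Cc2nc(co2)C(O)O1 | intermediate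
45 | 16'-O-triethylsilyl ether of the target macrodiolide | C/C=C/[C@H](O)C(C)(C)[C@@H]1C/C=C\[C@H]2O[C@H]2/C=C/C=C/c2nc(co2)C(=O)O[C@@H](C(C)(C)[C@@H](O[Si](CC)(CC)CC)/C=C/C)C\C=C/C=C\C=C/[C@H](OC)Cc2nc(co2)C(=O)O1 | intermediate
46 | CNP0284709.4: 30-membered bis-oxazole macrodiolide; half A 5E,7E, cis-(9S,10R)-oxirane, 11Z, 14S (acyloxy), 16S-OH, 17E; half B 6'R-OMe, 7'Z,9'Z,11'Z, 14'R (acyloxy), 16'S-OH, 17'E; C1 esterifies O14' and C1' esterifies O14 | C/C=C/[C@H](O)C(C)(C)[C@@H]1C/C=C\[C@H]2O[C@H]2/C=C/C=C/c2nc(co2)C(=O)O[C@@H](C(C)(C)[C@@H](O)/C=C/C)C\C=C/C=C\C=C/[C@H](OC)Cc2nc(co2)C(=O)O1 | target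

**Totals**
Total step count: 27. Longest linear sequence: 12 steps (16 to 27, from 24).

**Three steps most likely to fail**

Step 26 (the new step). Risks are oligomeric Tishchenko esters if dilution is insufficient, Lewis-acid opening of the divinyl oxirane by trivalent samarium, and a slow ring-closing hemiacetalisation. The fallback uses known chemistry and sets out from 41 and 13. MnO2 oxidation of 41 gives the phosphonate aldehyde F1. An ordinary intermolecular Evans–Tishchenko reaction of F1 with ketol 13 (same samarium catalyst, THF, −10 °C) gives the ester epoxy alcohol F2, with C16 set anti as before. TEMPO/PhI(OAc)2 oxidation of the primary alcohol gives the epoxy aldehyde F3, and a Wittig reaction with 14 gives the enal phosphonate F4. A macrocyclising Horner–Wadsworth–Emmons reaction (LiN(SiMe3)2, THF, 1 mM, −78 to 0 °C) then closes the ring at C5=C6 and comes back to the route at 45.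

Step 7. Z-allylic alcohols epoxidise slowly and with lower selectivity, the free ketol binds titanium, and the divinyl epoxy alcohol can be opened by the titanium reagent. The fallback sets out from 11 and epoxidises before the semi-reduction: Sharpless epoxidation of the enynol with the same tartrate gives the more robust alkynyl epoxy alcohol F5, and semi-hydrogenation of its alkyne (Pd on CaCO3 poisoned with Pb(OAc)2, quinoline) comes back at 13.

Step 24. The lithium alkoxide of the ketol in 16 can undergo retro-aldol cleavage, and the enone can intercept the phosphonate anion. The fallback sets out from 16 and masks the ketol transiently: Me3SiCl/imidazole gives the trimethylsilyl ether F6, olefination with 41 under the step 24 conditions gives the silylated seco compound F7, and citric acid in MeOH at 0 °C removes the trimethylsilyl group (the triethylsilyl ether survives), coming back at 42.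

**Further compounds**
F1 | step 26 | phosphonate aldehyde: 41 with the oxazol-4-ylmethanol oxidised to the 4-carbaldehyde | CCOP(=O)(Cc1nc(co1)C(=O)O[C@@H](C(C)(C)[C@@H](O[Si](CC)(CC)CC)/C=C/C)C\C=C/C=C\C=C/[C@H](OC)Cc1nc(C=O)co1)OCC
F2 | step 26 | ester epoxy alcohol: 13 acylated at O14 by the half B oxazole-4-carbonyl of F1, with C16 reduced to the 16S alcohol | C/C=C/[C@H](O)C(C)(C)[C@@H](OC(=O)c1coc(C[C@@H](OC)/C=C\C=C/C=C\C[C@@H](OC(=O)c2coc(CP(=O)(OCC)OCC)n2)C(C)(C)[C@@H](O[Si](CC)(CC)CC)/C=C/C)n1)C/C=C\[C@H]1O[C@H]1CO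
F3 | step 26 | epoxy aldehyde from F2 (primary alcohol oxidised) | C/C=C/[C@H](O)C(C)(C)[C@@H](OC(=O)c1coc(C[C@@H](OC)/C=C\C=C/C=C\C[C@@H](OC(=O)c2coc(CP(=O)(OCC)OCC)n2)C(C)(C)[C@@H](O[Si](CC)(CC)CC)/C=C/C)n1)C/C=C\[C@H]1O[C@H]1C=O
F4 | step 26 | enal phosphonate: F3 homologated to the (E)-enal | C/C=C/[C@H](O)C(C)(C)[C@@H](OC(=O)c1coc(C[C@@H](OC)/C=C\C=C/C=C\C[C@@H](OC(=O)c2coc(CP(=O)(OCC)OCC)n2)C(C)(C)[C@@H](O[Si](CC)(CC)CC)/C=C/C)n1)C/C=C\[C@H]1O[C@H]1/C=C/C=O
F5 | step 7 | (2E,6S)-6-hydroxy-9-[(2R,3S)-3-(hydroxymethyl)oxiran-2-yl]-5,5-dimethylnon-2-en-8-yn-4-one | C/C=C/C(=O)C(C)(C)[C@@H](O)CC#C[C@H]1O[C@H]1CO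
F6 | step 24 | O14-trimethylsilyl ether of 16 | C/C=C/C(=O)C(C)(C)[C@@H](O[Si](C)(C)C)C/C=C\[C@H]1O[C@H]1/C=C/C=O
F7 | step 24 | O14-trimethylsilyl ether of 42 | C/C=C/C(=O)C(C)(C)[C@@H](O[Si](C)(C)C)C/C=C\[C@H]1O[C@H]1/C=C/C=C/c1nc(co1)C(=O)O[C@@H](C(C)(C)[C@@H](O[Si](CC)(CC)CC)/C=C/C)C\C=C/C=C\C=C/[C@H](OC)Cc1nc(CO)co1
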